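The synthesis rests on treating the C7–C8 unit as a hydrogenated alkene. C7 (benzylic, on ring A, the 3,4,5-trimethoxyphenyl ring) and C8 (bearing the methyl group and the ether oxygen to ring B) are neighbouring O–C–H carbons in an erythro relationship. The two hydrogens can therefore be delivered together to one face of a C7=C8 bond whose oxygens are cis. A single enantioselective rhodium hydrogenation thus creates both stereocentres without touching the skeleton. Its substrate is the tetrasubstituted (Z)-enol acetate of a racemic α-aryloxy propiophenone. The acetate anchors rhodium, and ring B carries bromine as a hydrogenation-proof stand-in for the allyl group, which is installed afterwards.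

Key step: step 4

Assumption: neolignan locants are used (C7 = carbinol carbon on ring A, C8 = ether carbon, C9 = methyl; the target is 7S,8R = 1S,2R = erythro). The (R,R) antipode of the ligand is written by analogy with the sense of induction known for aryl enol acetates and enamides, and the commercial mirror-image ligand is taken instead should a trial run show attack on the other face.

Step 1
Reactants: 1 1-(3,4,5-trimethoxyphenyl)propan-1-one
Product: 2 (±)-2-bromo-1-(3,4,5-trimethoxyphenyl)propan-1-one
Conditions: CuBr2 (2.1 equiv), EtOAc–CHCl3 (1:1), reflux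
Reagents that add atoms: copper dibromide, [Cu+2].[Br-].[Br-]
Why: α-Halogenation of a ketone through its enol: CuBr2 hands bromine only to the enolised C8 position and, unlike free Br2, should spare the electron-rich ring A, while the racemic C8 centre formed here is of no consequence because step 3 flattens it.

Step 2
Reactants: 2 (±)-2-bromo-1-(3,4,5-trimethoxyphenyl)propan-1-one; 3 4-bromo-2,6-dimethoxyphenol
Product: 4 (±)-2-(4-bromo-2,6-dimethoxyphenoxy)-1-(3,4,5-trimethoxyphenyl)propan-1-one
Conditions: K2CO3 (1.5 equiv), butan-2-one, reflux
Reagents that add atoms: none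
Why: Williamson ether synthesis: the potassium phenoxide of 3 displaces the carbonyl-activated secondary bromide by SN2 to form the C8–O bond to ring B, the aryl bromide being inert to carbonate, and the product stays racemic by design.

Step 3
Reactants: 4 (±)-2-(4-bromo-2,6-dimethoxyphenoxy)-1-(3,4,5-trimethoxyphenyl)propan-1-one
Product: 6 (Z)-2-(4-bromo-2,6-dimethoxyphenoxy)-1-(3,4,5-trimethoxyphenyl)prop-1-en-1-yl acetate, via lithium (Z)-enolate 5 (not isolated)
Conditions: LiN(SiMe3)2 (1.1 equiv), THF, −78 °C; then Ac2O (1.5 equiv), −78 → 0 °C; recrystallisation to the pure (Z) isomer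
Reagents that add atoms: acetic anhydride, CC(=O)OC(C)=O
Why: Kinetic enolisation followed by O-acylation of a lithium enolate: lithium held between the carbonyl oxygen and the aryloxy oxygen (helped by an ortho-methoxy group of ring B) during deprotonation should place the two oxygens cis, acetylation at carbon would have to build a quaternary centre and is therefore slow, and both enantiomers of 4 converge on one achiral alkene.

Step 4
Reactants: 6 (Z)-2-(4-bromo-2,6-dimethoxyphenoxy)-1-(3,4,5-trimethoxyphenyl)prop-1-en-1-yl acetate
Product: 7 (1S,2R)-2-(4-bromo-2,6-dimethoxyphenoxy)-1-(3,4,5-trimethoxyphenyl)propyl acetate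
Conditions: [Rh(cod)2]BF4 (5 mol %), (R,R)-Me-DuPhos (1,2-bis[(2R,5R)-2,5-dimethylphospholan-1-yl]benzene, 5.5 mol %), H2 (30 bar), CH2Cl2, 25 → 40 °C
Reagents that add atoms: none
Why: Proposed new method: hydrogenation of cod frees the cation [Rh((R,R)-Me-DuPhos)]+, which should bind 6 through the C7=C8 π bond and the acetate carbonyl oxygen, add H2 oxidatively (monovalent to trivalent rhodium), pass one hydride to C8 by migratory insertion to leave a five-membered acyloxy-chelated C7–Rh alkyl, and form the C7–H bond by reductive elimination, so that both hydrogens arrive from the metal-bound face. The closest known reaction types are the rhodium-bisphospholane hydrogenation of trisubstituted enol acetates and of tetrasubstituted β,β-disubstituted enamides and the iridium N,P-ligand hydrogenation of tetrasubstituted alkenes, whereas an acyclic, fully substituted enol acetate that also carries an aryloxy group has not been reduced in this way. No ring is closed and no skeletal bond is made. The relative configuration is controlled by the substrate alone, since suprafacial delivery to an alkene with cis oxygens puts OAc and OAr on the same side of the Fischer projection (erythro), while the absolute configuration at C7 (S), and through the syn addition at C8 (R), is controlled by the C2-symmetric ligand, whose blocked quadrants decide which alkene face can chelate productively. The step needs enantioface selectivity, secured by the two-point binding through the acetate, and chemoselectivity, secured by having bromine instead of the reducible allyl group on ring B, an aryl bromide being inert to this catalyst and H2. The methyl-substituted phospholane is chosen because a tetrasubstituted alkene needs the most open ligand pocket, and CH2Cl2 is used so that no donor solvent competes with the weak acetate donor or solvolyses the enol ester.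

Step 5
Reactants: 7 (1S,2R)-2-(4-bromo-2,6-dimethoxyphenoxy)-1-(3,4,5-trimethoxyphenyl)propyl acetate; 8 allyltributylstannane
Product: 9 (1S,2R)-2-(4-allyl-2,6-dimethoxyphenoxy)-1-(3,4,5-trimethoxyphenyl)propyl acetate
Conditions: Pd(PPh3)4 (5 mol %), toluene (degassed), 100 °C
Reagents that add atoms: allyltributylstannane (8), C=CC[Sn](CCCC)(CCCC)CCCC
Why: Stille coupling: zerovalent palladium inserts into the aryl C–Br bond of ring B, the allyl group is transferred from tin and reductive elimination forms the aryl–allyl bond under neutral conditions that leave the acetate, the ethers and the C7 and C8 configurations untouched.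

Step 6
Reactants: 9 (1S,2R)-2-(4-allyl-2,6-dimethoxyphenoxy)-1-(3,4,5-trimethoxyphenyl)propyl acetate
Product: 10 (1S,2R)-2-(4-allyl-2,6-dimethoxyphenoxy)-1-(3,4,5-trimethoxyphenyl)propan-1-ol
Conditions: K2CO3 (0.2 equiv), MeOH, 0 °C → rt
Reagents that add atoms: none
Why: Base-catalysed transesterification: methoxide attacks the acetyl carbonyl and not C7, so the C7–O bond and both configurations are retained, and carbonate at room temperature is far too weak to move the allyl double bond into conjugation.

Compound list
1 | 1-(3,4,5-trimethoxyphenyl)propan-1-one | CCC(=O)c1cc(OC)c(OC)c(OC)c1 | starting material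
2 | (±)-2-bromo-1-(3,4,5-trimethoxyphenyl)propan-1-one (racemic) | CC(Br)C(=O)c1cc(OC)c(OC)c(OC)c1 | intermediate
3 | 4-bromo-2,6-dimethoxyphenol | Oc1c(OC)cc(Br)cc1OC | starting material
4 | (±)-2-(4-bromo-2,6-dimethoxyphenoxy)-1-(3,4,5-trimethoxyphenyl)propan-1-one (racemic) | CC(Oc1c(OC)cc(Br)cc1OC)C(=O)c1cc(OC)c(OC)c(OC)c1 | intermediate
5 | lithium (Z)-2-(4-bromo-2,6-dimethoxyphenoxy)-1-(3,4,5-trimethoxyphenyl)prop-1-en-1-olate (not isolated) | [Li+].[O-]/C(c1cc(OC)c(OC)c(OC)c1)=C(C)\Oc1c(OC)cc(Br)cc1OC | intermediate
6 | (Z)-2-(4-bromo-2,6-dimethoxyphenoxy)-1-(3,4,5-trimethoxyphenyl)prop-1-en-1-yl acetate | CC(=O)O/C(c1cc(OC)c(OC)c(OC)c1)=C(C)\Oc1c(OC)cc(Br)cc1OC | intermediate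
7 | (1S,2R)-2-(4-bromo-2,6-dimethoxyphenoxy)-1-(3,4,5-trimethoxyphenyl)propyl acetate | Brc1cc(OC)c(O[C@H](C)[C@@H](OC(C)=O)c2cc(OC)c(OC)c(OC)c2)c(OC)c1 | intermediate
8 | allyltributylstannane | C=CC[Sn](CCCC)(CCCC)CCCC | starting material
9 | (1S,2R)-2-(4-allyl-2,6-dimethoxyphenoxy)-1-(3,4,5-trimethoxyphenyl)propyl acetate | C=CCc1cc(OC)c(O[C@H](C)[C@@H](OC(C)=O)c2cc(OC)c(OC)c(OC)c2)c(OC)c1 | intermediate
10 | (1S,2R)-2-(4-allyl-2,6-dimethoxyphenoxy)-1-(3,4,5-trimethoxyphenyl)propan-1-ol | C=CCc1cc(OC)c(O[C@H](C)[C@@H](O)c2cc(OC)c(OC)c(OC)c2)c(OC)c1 | target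

Total step count: 6
Longest linear sequence: 6 steps (1 → 2 → 4 → 6 → 7 → 9 → 10)

Steps most likely to fail

1. Step 4 (the step that carries the label).
- **What may go wrong:**
  - The fully substituted, only weakly chelating alkene may fail to bind to rhodium, so that there is no turnover.
  - The two alkene faces may be poorly distinguished.
  - The aryloxy group may be lost by β-elimination from the C7-bound alkylrhodium intermediate.
  - Reversible hydride insertion may scramble the alkene geometry before reduction and erode the erythro purity.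
- **Fallback:** this uses known chemistry only, with the chiral pool for C8 and a chelation-controlled reduction for C7. It sets out from phenol 3 and comes back at acetate 7. A Mitsunobu reaction of 3 with methyl (S)-lactate (PPh3, DIAD, THF, 0 °C → rt) inverts the lactate carbon and should give methyl (R)-2-(4-bromo-2,6-dimethoxyphenoxy)propanoate F1. MeNHOMe·HCl and i-PrMgCl (THF, −20 °C) turn it into the Weinreb amide (R)-2-(4-bromo-2,6-dimethoxyphenoxy)-N-methoxy-N-methylpropanamide F2. Commercial 3,4,5-trimethoxyphenylmagnesium bromide (THF, 0 °C) stops at the ketone stage and gives (R)-2-(4-bromo-2,6-dimethoxyphenoxy)-1-(3,4,5-trimethoxyphenyl)propan-1-one F3. Zn(BH4)2 (Et2O, −30 °C) ties the carbonyl and aryloxy oxygens into a five-membered zinc chelate and delivers hydride from the side of the C8 hydrogen. This should give the erythro alcohol (1S,2R)-2-(4-bromo-2,6-dimethoxyphenoxy)-1-(3,4,5-trimethoxyphenyl)propan-1-ol F4. Ac2O, pyridine and catalytic DMAP (CH2Cl2, rt) then give 7.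

2. Step 3.
- **What may go wrong:** chelation may be incomplete, so that geometric purity is lost. The enolate may also be consumed by C-acylation or by proton transfer from the anhydride.
- **Fallback:** a silicon detour with purification of the alkene geometry, setting out from ketone 4 and coming back at enol acetate 6. Enolate 5 is generated as before but trapped with Me3SiCl, which reacts only at oxygen. The product [(Z)-2-(4-bromo-2,6-dimethoxyphenoxy)-1-(3,4,5-trimethoxyphenyl)prop-1-en-1-yl]oxy(trimethyl)silane F5 is freed from its geometric isomer on Et3N-deactivated silica. t-BuOK (THF, −40 °C) cleaves the O–Si bond with retention of the alkene geometry to the amine-free potassium (Z)-2-(4-bromo-2,6-dimethoxyphenoxy)-1-(3,4,5-trimethoxyphenyl)prop-1-en-1-olate F6, which Ac2O acetylates at oxygen to give 6. The geometry is to be confirmed by an NOE experiment between the C9 methyl group and H2/H6 of ring A before any hydrogenation.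

3. Step 5.
- **What may go wrong:** oxidative addition into the electron-rich aryl bromide may be slow. At the temperature then required, the allyl double bond may migrate into conjugation with ring B.
- **Fallback:** the polarity is reversed, with ring B as the nucleophile and allyl as the electrophile. It sets out from bromide 7 and comes back at 9. Miyaura borylation (bis(pinacolato)diboron, Pd(dppf)Cl2, KOAc, dioxane, 85 °C) is carried out while no allyl group is yet present. It should give (1S,2R)-2-[2,6-dimethoxy-4-(4,4,5,5-tetramethyl-1,3,2-dioxaborolan-2-yl)phenoxy]-1-(3,4,5-trimethoxyphenyl)propyl acetate F7. A Suzuki–Miyaura-type allylation with allyl bromide (Pd(PPh3)4, CsF, THF, 50 °C) then gives 9. It runs through an easily formed π-allyl complex of divalent palladium at a lower temperature.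

Further compounds
F1 | step 4 | methyl (R)-2-(4-bromo-2,6-dimethoxyphenoxy)propanoate | C[C@@H](Oc1c(OC)cc(Br)cc1OC)C(=O)OC
F2 | step 4 | (R)-2-(4-bromo-2,6-dimethoxyphenoxy)-N-methoxy-N-methylpropanamide | C[C@@H](Oc1c(OC)cc(Br)cc1OC)C(=O)N(C)OC
F3 | step 4 | (R)-2-(4-bromo-2,6-dimethoxyphenoxy)-1-(3,4,5-trimethoxyphenyl)propan-1-one | C[C@@H](Oc1c(OC)cc(Br)cc1OC)C(=O)c1cc(OC)c(OC)c(OC)c1
F4 | step 4 | (1S,2R)-2-(4-bromo-2,6-dimethoxyphenoxy)-1-(3,4,5-trimethoxyphenyl)propan-1-ol | Brc1cc(OC)c(O[C@H](C)[C@@H](O)c2cc(OC)c(OC)c(OC)c2)c(OC)c1
F5 | step 3 | [(Z)-2-(4-bromo-2,6-dimethoxyphenoxy)-1-(3,4,5-trimethoxyphenyl)prop-1-en-1-yl]oxy(trimethyl)silane | C[Si](C)(C)O/C(c1cc(OC)c(OC)c(OC)c1)=C(C)\Oc1c(OC)cc(Br)cc1OC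
F6 | step 3 | potassium (Z)-2-(4-bromo-2,6-dimethoxyphenoxy)-1-(3,4,5-trimethoxyphenyl)prop-1-en-1-olate | [K+].[O-]/C(c1cc(OC)c(OC)c(OC)c1)=C(C)\Oc1c(OC)cc(Br)cc1OC
F7 | step 5 | (1S,2R)-2-[2,6-dimethoxy-4-(4,4,5,5-tetramethyl-1,3,2-dioxaborolan-2-yl)phenoxy]-1-(3,4,5-trimethoxyphenyl)propyl acetate | CC1(C)OB(OC1(C)C)c1cc(OC)c(O[C@H](C)[C@@H](OC(C)=O)c2cc(OC)c(OC)c(OC)c2)c(OC)c1
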